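In a one-step world, substrate meets partner and product climbs until the limiting reagent has turned, which in the violet run means substrate, at 0.100 M.

| flask | substrate | partner | time |
|---|---|---|---|
| violet | 0.100 M | 0.200 M |  |
| blue | 0.100 M | 0.100 M |  |
| green | 0.300 M | 0.200 M |  |
| teal | 0.100 M | 0.0570 M | 16 min |

| run | time / min | [product] / M |
|---|---|---|
| violet run | 2.7 | 0.0387 |
| violet run | 5.3 | 0.0529 |
| violet run | 8.0 | 0.0604 |
| violet run | 11 | 0.0644 |
| violet run | 13 | 0.0654 |
| violet run | 16 | 0.0670 |
| blue run | 2.7 | 0.0259 |
| blue run | 5.3 | 0.0376 |
| blue run | 8.0 | 0.0432 |
| blue run | 11 | 0.0482 |
| blue run | 13 | 0.0493 |
| blue run | 16 | 0.0518 |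
| green run | 2.7 | 0.0816 |
| green run | 5.3 | 0.1031 |
| green run | 8.0 | 0.1135 |
| green run | 11 | 0.1193 |
| green run | 13 | 0.1217 |
| green run | 16 | 0.1241 |

(readings scatter by 3 × 10⁻⁴ M)

* how the opening rate goes with [partner] round the charge of the violet run: the exponent of the rate at two percent of substrate gone to product
* how the opening rate goes with [substrate] round the charge of the violet run: the exponent of the rate at two percent of substrate gone to product (one fixed amount of product, the same in the runs compared)
* product in the teal run at 16 min, as a share of the substrate charged

- Overall: substrate + partner -> product.
- Constant volume, constant temperature.
- Readings of a species count what is bound in complexes too.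
- "The second partner" is partner.
- An order is taken over about fifteen percent of the charge, up and down.

Does the violet run obey that world? At 16 min it holds 0.0670 M of product. A one-step rate, proportional to both reactants, would then stand at 0.219 of its opening value. The readings give 0.0372 for the last interval against the first, far less. So the violet run does not obey it.

How strongly does the first stretch respond to the charges? Product in the blue run over product in the violet run at 2.7 min is 0.669, an exponent of 0.579 in partner. Green over violet gives 0.679 in substrate. These are averages over a stretch, not opening values: at that time the product of the violet run already equals 38.7% of its substrate charge.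

What stays nearly constant at 16 min? Take the product odds, product made over charged substrate not in product. They are 2.03 in the violet run and 1.07 in the blue run, so at this one substrate charge, twice the partner goes with nearly twice the odds. Dividing by the charge ratio of partner to substrate gives 1.02 and 1.07. Their mean, 1.04, is the odds factor: product odds at 16 min per unit of charge ratio.

Frozen at that value, the factor gives the teal run odds of 0.596, so a share of 37.3%. That lies below the 57.0% that its partner, now the limiting reagent, allows.

The forecast gives 0.55 (0.3 to 0.85) in partner, 0.6 (0.3 to 0.9) in substrate and 37% (33% to 41%) for the teal run, on a ground different from the odds factor: “The catalyst is probably dying, or product is inhibiting it.”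

The flask gives 0.65 in partner, 1.0 in substrate and 37.2% for the teal run.

    substrate + partner → product + by-product (3.114 M⁻¹ min⁻¹)
    2 partner ⇌ idle reagent dimer, settled at all times (8.340 M⁻¹)
    2 substrate → homo dimer (1.236 M⁻¹ min⁻¹)

Where the same amount of product has been made, the green run goes 3.0 times as fast as the violet run. The teal run's own odds factor reads 1.04, beside 1.04. That factor was taken from the violet and blue runs. The charge ratio of the green run and 1.04 give odds of 0.697, so 0.123 M of product at 16 min, and the reading of the green run there is 0.1241 M.

The earlier runs and the new flask were computed for an exercise; scatter was added.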